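Slowness hides the choice: target arrives late, through two intermediates, so we pick the next run by how substrate divides rather than by the yield of target read at a given time.

| flask | substrate | partner | second reagent | third reagent | remark | time |
|---|---|---|---|---|---|---|
| eta | 0.065 M | 0.163 M | 0.0845 M | 0.078 M | run made earlier |  |
| beta | 0.065 M | 0.11 M | 0.0845 M | 0.078 M | run made earlier |  |
| theta | 0.065 M | 0.24 M | 0.0845 M | 0.078 M | run made earlier |  |
| zeta | 0.033 M | 0.163 M | 0.0845 M | 0.078 M | run made earlier |  |
| amber | 0.065 M | 0.163 M | 0.0845 M | 0.0780 M | everything together at the start | 30 min |
| grey | 0.065 M (fed, over 20 min) | 0.163 M | 0.0845 M | 0.0780 M | all else is in the flask from the start; the feed brings no volume worth counting | 30 min |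
| violet | 0.065 M | 0.163 M | 0.0845 M (fed, over 20 min) | 0.0780 M | all else is in the flask from the start; the feed brings no volume worth counting | 30 min |

| run | time / min | target / % | side product A / % |
|---|---|---|---|
| eta | 1.33 | 1.5 | 7.2 |
| eta | 2.00 | 0.6 | 9.9 |
| eta | 3.00 | 0 | 12.1 |
| eta | 5.00 | 3.2 | 18.8 |
| eta | 8.00 | 6.4 | 24.0 |
| eta | 12.0 | 13.0 | 27.4 |
| eta | 20.0 | 20.7 | 32.4 |
| beta | 4.00 | 1.2 | 16.1 |
| beta | 8.00 | 6.3 | 26.7 |
| beta | 12.0 | 8.2 | 29.4 |
| beta | 15.0 | 11.6 | 32.5 |
| beta | 20.0 | 16.6 | 34.5 |
| beta | 25.0 | 16.1 | 36.6 |
| beta | 30.0 | 20.4 | 38.3 |
| theta | 2.50 | 1.2 | 11.4 |
| theta | 4.00 | 3.1 | 16.5 |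
| theta | 6.00 | 5.0 | 19.5 |
| theta | 8.00 | 10.3 | 21.9 |
| theta | 12.0 | 16.0 | 25.1 |
| theta | 20.0 | 25.9 | 27.2 |
| theta | 30.0 | 32.1 | 28.2 |
| zeta | 6.00 | 5.4 | 22.3 |
| zeta | 12.0 | 12.6 | 30.1 |
| zeta | 20.0 | 25.2 | 33.3 |
| zeta | 25.0 | 28.5 | 34.4 |
| zeta | 30.0 | 29.5 | 35.8 |

(standard deviation of a reading: 1 percentage point)

- in percentages every species weighs as the substrate in it: one side product B counts as two
- what was read earlier has a scatter of 1 percentage point, one standard deviation
- reactions considered so far: substrate + partner -> intermediate A; substrate + second reagent -> side product A; third reagent + intermediate B -> target; substrate <-> dormant form; second reagent + intermediate A -> intermediate B; substrate + intermediate A -> side product B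

- the flask that comes out highest in share of target in target plus side product A, or "all alike" when all lie within 1.5 percentage points (amber / grey / violet / all alike)
- share of target in target plus side product A at the end, amber
- share of target in target plus side product A at the end, grey
- share of target in target plus side product A at the end, violet

Substrate is the limiting reagent, charged lower at 0.065 M than second reagent at 0.0845 M, so we write its balance. Substrate leaves with partner towards target, or with second reagent into side product A; it also passes into dormant form and, with intermediate A, into side product B, and our split below counts neither of these. In the eta run, between 8.00 min and 20.0 min, target gained 14 percentage points and side product A gained 8.4 points, a ratio of 1.70. At 12.0 min, the charge less what those two products took leaves [second reagent] near 0.0582 M. So we read a selectivity factor κ, the substrate going with partner per substrate going with second reagent at equal concentrations, of 0.608. It is a rough reading: each value carries 1 point, and partner is taken as charged.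

The split is then κ[partner]/[second reagent]. As charged it is 1.17, which gives finished material a target share of 54.0 %; amber and grey charge partner and second reagent alike, so we reckon that share for both. Violet has received on average half of its second reagent during the feed, so, counting none of it as used, the split in that stretch is 2.35, higher than as charged, and the share of material finished then is 70.1 %. We would charge violet.

The forecast chooses violet too, with amber 44 %, grey 46 % and violet 72 % at 30 min, holding that in violet intermediate A “captures second reagent much faster than substrate does”. Our shares differ from these numbers: they are for finished material, not for that time.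

The flasks give amber 43.3 %, grey 39.5 % and violet 63.5 %, violet standing highest.

    substrate + partner → intermediate A (k = 0.00580 /M/s)
    substrate + second reagent → side product A (k = 0.0120 /M/s)
    third reagent + intermediate B → target (k = 0.0980 /M/s)
    substrate ⇌ dormant form (K = 2.20, k = 8.30 × 10⁻⁴ /s)
    second reagent + intermediate A → intermediate B (k = 0.0330 /M/s)
    substrate + intermediate A → side product B (k = 0.0240 /M/s)

In grey at 15.4 min, substrate passed to intermediate A at 1.1 times the rate at which it passed into side product A. At 30.0 min, grey still held 7.22 % of intermediate A and 2.10 % of intermediate B. With the partner and second reagent left in violet at 30.0 min, κ gives a split of 1.47. For a grey run with partner at 0.65 M, κ gives 4.68, and that flask's target and both intermediates stand at 4.22 times its side product A.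

The earlier runs and the new flask come from a simulation for an exercise.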